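The numbers in the tables were generated by integration for an exercise.

The easy step comes first: I turn every percentage into mM, so the winter flask and the dawn flask can stand side by side.

| flask | Q | Z | remark | time |
|---|---|---|---|---|
| winter | 15 mM | 60 mM | the very flask that is asked about, followed so far |  |
| dawn | 30 mM | 60 mM | run made earlier |  |
| flask | 15 mM | 60.0 mM |  | 40 h |

| run | time / h | X / % | Q / % |
|---|---|---|---|
| winter | 0.417 | 0.3 | 95.7 |
| winter | 1.00 | 0.7 | 90.4 |
| winter | 2.00 | 3.2 | 83.0 |
| winter | 3.00 | 6.1 | 77.5 |
| winter | 4.00 | 8.5 | 72.8 |
| winter | 6.00 | 14.0 | 64.4 |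
| winter | 8.00 | 19.2 | 57.5 |
| dawn | 2.00 | 1.0 | 92.0 |
| dawn | 6.00 | 6.7 | 82.7 |
| dawn | 12.0 | 13.3 | 73.4 |
| dawn | 15.0 | 15.5 | 70.6 |
| dawn | 25.0 | 18.9 | 65.8 |
| dawn | 30.0 | 19.3 | 64.8 |
| dawn | 40.0 | 18.4 | 66.6 |

(scatter of a reading: 0.3 percentage points)

- why nothing more happens at 40 h, or that something still does (for what has run out or reacted, a solid counts together with what of it has only dissolved) (forward and back rates have come level / Z has run out first / all of Q has reacted / it is still moving)
- X at 40 h, in percent of the Q charged

- Q is a solid; its amount is given per volume of the solution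
- at the start none of Q is in solution
- what has only dissolved of Q counts as not reacted
- the reaction counts as stopped when no species that holds the Q changes by six tenths of a point or more over the second half of the time

In the first hours the solid dissolves and little else shows. By 2.00 h, winter has lost 2.55 mM of Q and dawn 2.40 mM, though dawn holds twice the charge, so the loss looks zero order in the charge of solid.

In the middle X follows at one pace in both runs: at 6.00 h, winter reads 2.10 mM and dawn 2.01 mM. Dawn has lost 5.19 mM of Q by then, so something unseen holds the difference.

At the end dawn tops out. The highest X read there, 5.79 mM, I call the ceiling: a reading of the peak X in mM, which I expect from a flask charged with 60 mM of Z while its solid stands. Dawn's Q loss at that reading, 10.6 mM, is less than winter's charge of 15 mM, so I expect solid to stand in winter and reckon 38.6% of X. The last dawn X is 0.9 percentage points lower, against a scatter of 0.3 points, so I take the top for a turning point and the winter flask as still moving.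

The forecast says 36.5%, from 31% to 39.5%, and forward and back rates have come level: “so this is reversible equilibrium”. My X is higher than its figure.

The winter flask gives 36.1% of X, and on the stop question, it is still moving: a share moves 3.7 points over the second half of the time, and at 400 h X stands at 0.171%.

    Q ⇌ G, rate k1*(cs1 - [G]) while solid is left; crystals form when [G] > cs1 (solubility = 4.80 mM, k = 9.70 × 10⁻⁵ s⁻¹)
    G + Z ⇌ X (K = 180 L mol⁻¹, k = 0.00100 L mol⁻¹ s⁻¹)
    Z → D (k = 1.90 × 10⁻⁵ s⁻¹)

At 40 h, the winter flask holds 5.42 mM of X, less than the ceiling of 5.79 mM. For a further flask charged with 25 mM of Q and run as long, the ceiling gives 23.2%. That flask holds 21.6% of X, with Q at 58.7%.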